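The earlier runs and the new flask were computed for substances that don't exist; the scatter is artificial.

The vessel is closed and holds a racemate over a single-handed catalyst, so the curve to watch is left-handed product against the reagent charged.

| setting | larch | ash | flask |
|---|---|---|---|
| left-handed substrate | 0.50 M | 0.50 M | 0.50 M |
| right-handed substrate | 0.50 M | 0.50 M | 0.50 M |
| reagent | 0.75 M | 3 M | 1.50 M |
| free catalyst | 0.25 mM | 0.25 mM | 0.25 mM |
| remark | run made earlier | run made earlier |  |

- larch (time / min: left-handed product / %): 8.00: 3.6; 15.0: 5.9; 30.0: 10.4; 60.0: 17.1; 120: 24.6
- ash (time / min: left-handed product / %): 8.00: 9.4; 15.0: 15.9; 30.0: 25.8; 60.0: 38.3; 120: 46.3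

(each reading ± 0.5 percentage points)

- free catalyst is single-handed; left-handed substrate and right-handed substrate are mirror images of each other, charged as a racemate, each of them at the stated concentration
- what was read earlier has a scatter of 0.5 percentage points, one standard deviation
- what may be going on: reagent + catalyst intermediate A -> free catalyst + left-handed product; free catalyst + left-handed substrate <-> catalyst intermediate A; free catalyst -> spent catalyst; reagent + catalyst intermediate B -> free catalyst + right-handed product; free catalyst + right-handed substrate <-> catalyst intermediate B

* apparent order in reagent when 50% of the left-handed substrate and right-handed substrate together are converted (percent change of the rate of making left-handed product for one percent more reagent charged)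
* factor on the rate of making left-handed product when 50% of the left-handed substrate and right-handed substrate together are converted if reagent is charged twice over

The flask has twice the reagent of larch, and ash has twice the reagent of the flask, with everything else equal. So ash is the flask with its reagent doubled. For the start I take the geometric mean of the two runs, which gives 5.82% left-handed product at 8.00 min; a doubling of reagent is worth a factor of 1.62 there.

For the bend I reckon as if free catalyst and left-handed substrate keep their binding in balance. Free catalyst then cancels: product formed per catalyst lost goes with c(reagent) times c(left-handed substrate). So the logarithm of left-handed substrate charged over left-handed substrate remaining, divided by the reagent charged, should read alike at equal catalyst lost, not at equal times. At 30.0 min the two runs differ, larch 0.311 L mol⁻¹ and ash 0.242 L mol⁻¹, so I use the measure at the last reading alone, and it is an assumption of mine that the catalyst lost is roughly alike there. At 120 min larch reads 0.903 L mol⁻¹ and ash 0.868 L mol⁻¹. Their mean, 0.885 L mol⁻¹, is my reach per reagent.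

On that same assumption, it puts left-handed product in the flask at 36.8% of the pair at 120 min, bending toward the left-handed charge, 50.0% of the pair. Ash reads 38.3% at 60.0 min, about that level in half the time, so I expect the factor at the asked conversion to stand above 1.62. The forecast gives an order of 1.9 and a factor of 2.8, counting “less catalyst death because the point is reached sooner”.

The flask gives an order of 3.8 and a factor of 4.59, higher than the forecast's 2.8.

    reagent + catalyst intermediate A → free catalyst + left-handed product (k = 43.0 L mol⁻¹ min⁻¹)
    free catalyst + left-handed substrate ⇌ catalyst intermediate A (K = 7.70 L mol⁻¹, k = 810 L mol⁻¹ min⁻¹)
    free catalyst → spent catalyst (k = 0.0270 min⁻¹)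
    reagent + catalyst intermediate B → free catalyst + right-handed product (k = 6.50 L mol⁻¹ min⁻¹)
    free catalyst + right-handed substrate ⇌ catalyst intermediate B (K = 4.10 L mol⁻¹, k = 1000 L mol⁻¹ min⁻¹)

The flask reaches the asked conversion at 2.83 h, and at 3.00 h spent catalyst stands at 72.9% of the catalyst charged. The reach per reagent of 0.885 L mol⁻¹ gave 36.8% at 120 min; the flask holds 33.5% left-handed product at 1.50 h and 41.5% at 3.00 h.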